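**Retrosynthetic overview**

1. The arene is bought as methylhydroquinone. The dihydropyran ring is the only ring made, and it is closed last, by forming C4–C4a (ring order: arene purchased, then pyran ring in step 14).
2. Enabling feature: in the pyran ring C2 is fully substituted, C3–C4 is a bare CH2–CH2 bridge, and C4a is the only position ortho to O1 that is open (C8 carries the methyl). The ring therefore unzips at C4–C4a to an aryl tert-alkyl ether with a vinyl group (C3=C4) on C2 and bromine on C4a. 9-BBN hydroboration of that vinyl group and intramolecular B-alkyl Suzuki–Miyaura coupling close it again in one pot, with the whole side chain in place.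
3. O1–C2 and the C2 stereocentre come from a Pd-catalysed asymmetric O-allylation of bromophenol 3 with the E-allylic carbonate 20 of the complete C20 chain.
4. C20 chain: C2'–C3' by B-alkyl Suzuki coupling of a diene-derived borane with E-vinyl iodide 15 (geometry from alkyne carboalumination); C5'–C6' by propargylation of a terminal epoxide.
5. anti-Diol (7'S,8'R): Sharpless epoxidation of geraniol, then Payne rearrangement/thiolate opening, which inverts the future C7'.

Key step: step 14

In step 13 the ligand antipode that gives the 3S ether from the E-carbonate is the one used.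

**Route**

Step 1
Reactants: 1 2-methylbenzene-1,4-diol
Product: 2 2-methyl-4-[(triisopropylsilyl)oxy]phenol
Conditions: TIPSCl (1.0 equiv), imidazole, DMF, 0 °C to rt
Reagents that add atoms: chlorotriisopropylsilane, CC(C)[Si](Cl)(C(C)C)C(C)C
Why: Silyl ether formation is expected at the hydroxyl that is not flanked by the methyl group, because the bulky silyl chloride discriminates between the two phenols on steric grounds.

Step 2
Reactants: 2 2-methyl-4-[(triisopropylsilyl)oxy]phenol
Product: 3 2-bromo-6-methyl-4-[(triisopropylsilyl)oxy]phenol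
Conditions: NBS, i-Pr2NH (cat.), CH2Cl2, 0 °C
Reagents that add atoms: N-bromosuccinimide, O=C1CCC(=O)N1Br
Why: Electrophilic aromatic bromination is directed by the free hydroxyl to its only open ortho position (para is occupied by the silyloxy group), which is the carbon that becomes C4a.

Step 3
Reactants: 4 geraniol
Product: 5 [(2R,3R)-3-methyl-3-(4-methylpent-3-en-1-yl)oxiran-2-yl]methanol
Conditions: t-BuOOH, Ti(OiPr)4 (cat.), D-(−)-diethyl tartrate (cat.), 4 Å molecular sieves, CH2Cl2, −20 °C
Reagents that add atoms: tert-butyl hydroperoxide, CC(C)(C)OO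
Why: Sharpless asymmetric epoxidation of the E-allylic alcohol with the D-(−)-tartrate should deliver oxygen to the face that gives the (2R,3R)-epoxide, which fixes the future C8' directly and the future C7' after one inversion.

Step 4
Reactants: 5 [(2R,3R)-3-methyl-3-(4-methylpent-3-en-1-yl)oxiran-2-yl]methanol
Product: 6 (2R,3R)-3,7-dimethyl-1-(phenylsulfanyl)oct-6-ene-2,3-diol
Conditions: PhSH (slow addition), NaOH (0.5 M aq), t-BuOH, 70 °C
Reagents that add atoms: thiophenol, Sc1ccccc1
Why: Payne rearrangement–opening: the C1 alkoxide opens the epoxide at C2 with inversion to give a small equilibrium share of the terminal epoxide, which thiophenolate captures at its CH2 carbon much faster than it attacks the hindered trisubstituted epoxide, so the new secondary hydroxyl ends up anti to the untouched tertiary one.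

Step 5
Reactants: 6 (2R,3R)-3,7-dimethyl-1-(phenylsulfanyl)oct-6-ene-2,3-diol
Product: 8 (2R)-6-methyl-2-[(2S)-oxiran-2-yl]hept-5-en-2-ol, via sulfonium salt 7 (not isolated)
Conditions: Me3OBF4, CH2Cl2, rt; then NaH (1.0 equiv), THF, 0 °C
Reagents that add atoms: none
Why: S-Methylation turns the sulfide into a sulfonium leaving group that the neighbouring secondary alkoxide displaces in a 3-exo-tet Williamson-type closure, without touching either stereocentre.

Step 6
Reactants: 8 (2R)-6-methyl-2-[(2S)-oxiran-2-yl]hept-5-en-2-ol; 9 trimethyl(prop-1-yn-1-yl)silane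
Product: 11 (5S,6R)-6,10-dimethyl-1-(trimethylsilyl)undec-9-en-1-yne-5,6-diol, via propargyllithium reagent 10 (not isolated)
Conditions: 9 (3 equiv), n-BuLi, THF, −78 °C; then 8, DMPU, −78 to −20 °C; aqueous work-up
Reagents that add atoms: none
Why: The propargylic lithium reagent should open the terminal epoxide at its unsubstituted carbon by SN2 attack (one equivalent is spent on the free hydroxyl), and the low temperature is meant to keep Payne-type back-isomerisation of the tertiary alkoxide slow.

Step 7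
Reactants: 11 (5S,6R)-6,10-dimethyl-1-(trimethylsilyl)undec-9-en-1-yne-5,6-diol
Product: 12 (5S,6R)-6,10-dimethylundec-9-en-1-yne-5,6-diol
Conditions: K2CO3 (cat.), MeOH, rt
Reagents that add atoms: none
Why: Base-mediated methanolysis of the alkynyl C–Si bond (protodesilylation) should leave the diol and the olefin untouched.

Step 8
Reactants: 12 (5S,6R)-6,10-dimethylundec-9-en-1-yne-5,6-diol
Product: 13 (5S,6R)-6,10-dimethyl-5,6-bis[(triethylsilyl)oxy]undec-9-en-1-yne
Conditions: TESOTf (2.5 equiv), 2,6-lutidine, CH2Cl2, 0 °C to rt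
Reagents that add atoms: triethylsilyl trifluoromethanesulfonate, CC[Si](CC)(CC)OS(=O)(=O)C(F)(F)F
Why: The silyl triflate is reactive enough to cap the tertiary as well as the secondary hydroxyl, and both silyl ethers are removable by fluoride at the end.

Step 9
Reactants: 13 (5S,6R)-6,10-dimethyl-5,6-bis[(triethylsilyl)oxy]undec-9-en-1-yne
Product: 15 (1E,5S,6R)-1-iodo-2,6,10-trimethyl-5,6-bis[(triethylsilyl)oxy]undeca-1,9-diene, via alkenylalane 14 (not isolated)
Conditions: AlMe3, Cp2ZrCl2 (cat.), CH2Cl2, 0 °C to rt; then I2, THF, −30 °C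
Reagents that add atoms: trimethylaluminium, C[Al](C)C; iodine, II
Why: Negishi carboalumination adds methyl and aluminium syn across the terminal alkyne with the metal on the terminal carbon, and iodinolysis with retention should give the E-trisubstituted vinyl iodide that fixes the C3'=C4' geometry.

Step 10
Reactants: 16 (2E)-3-methylpent-2-en-4-yn-1-ol
Product: 17 (2E)-3-methylpenta-2,4-dien-1-ol
Conditions: H2 (1 atm), Pd/CaCO3 poisoned with Pb(OAc)2 (Lindlar-type), quinoline, EtOAc, 0 °C
Reagents that add atoms: none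
Why: Semi-hydrogenation of the terminal alkyne on poisoned palladium should stop at the diene and leave the existing E olefin untouched.

Step 11
Reactants: 17 (2E)-3-methylpenta-2,4-dien-1-ol; 15 (1E,5S,6R)-1-iodo-2,6,10-trimethyl-5,6-bis[(triethylsilyl)oxy]undeca-1,9-diene
Product: 19 (2E,6E,10S,11R)-3,7,11,15-tetramethyl-10,11-bis[(triethylsilyl)oxy]hexadeca-2,6,14-trien-1-ol, via bis-boron adduct 18 (not isolated)
Conditions: 9-BBN (2.2 equiv), THF, 0 °C to rt; then 15, Pd(dppf)Cl2·CH2Cl2 (cat.), AsPh3, Cs2CO3, DMF/H2O, rt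
Reagents that add atoms: none
Why: One equivalent of borane caps the hydroxyl as a borinate and the second adds to the terminal CH2 of the monosubstituted vinyl group (the trisubstituted olefin is inert), after which B-alkyl Suzuki–Miyaura coupling with the vinyl iodide should forge C2'–C3' with retention of olefin geometry.

Step 12
Reactants: 19 (2E,6E,10S,11R)-3,7,11,15-tetramethyl-10,11-bis[(triethylsilyl)oxy]hexadeca-2,6,14-trien-1-ol
Product: 20 methyl (2E,6E,10S,11R)-3,7,11,15-tetramethyl-10,11-bis[(triethylsilyl)oxy]hexadeca-2,6,14-trien-1-yl carbonate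
Conditions: ClCO2Me, pyridine, CH2Cl2, 0 °C
Reagents that add atoms: methyl chloroformate, COC(=O)Cl
Why: Acylation of the primary allylic alcohol installs the carbonate leaving group needed for ionisation by zerovalent palladium.

Step 13
Reactants: 20 methyl (2E,6E,10S,11R)-3,7,11,15-tetramethyl-10,11-bis[(triethylsilyl)oxy]hexadeca-2,6,14-trien-1-yl carbonate; 3 2-bromo-6-methyl-4-[(triisopropylsilyl)oxy]phenol
Product: 21 1-bromo-3-methyl-2-{[(3S,6E,10S,11R)-3,7,11,15-tetramethyl-10,11-bis[(triethylsilyl)oxy]hexadeca-1,6,14-trien-3-yl]oxy}-5-[(triisopropylsilyl)oxy]benzene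
Conditions: Pd2(dba)3·CHCl3 (cat.), trans-N,N'-bis[2-(diphenylphosphanyl)benzoyl]cyclohexane-1,2-diamine (cat.; enantiomer chosen for the 3S configuration of 21), CH2Cl2, rt
Reagents that add atoms: none
Why: Asymmetric Tsuji–Trost O-allylation: zerovalent palladium ionises the carbonate, the phenoxide attacks the more substituted terminus of the π-allyl complex inside the chiral pocket of the ligand, and this enantioface-selective C–O bond formation sets the tertiary ether centre (future C2, S), while the aryl bromide should not react with the palladium–ligand complex at room temperature.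

Step 14
Reactants: 21 1-bromo-3-methyl-2-{[(3S,6E,10S,11R)-3,7,11,15-tetramethyl-10,11-bis[(triethylsilyl)oxy]hexadeca-1,6,14-trien-3-yl]oxy}-5-[(triisopropylsilyl)oxy]benzene
Product: 23 (2S)-2,8-dimethyl-2-{(3E,7S,8R)-4,8,12-trimethyl-7,8-bis[(triethylsilyl)oxy]trideca-3,11-dien-1-yl}-6-[(triisopropylsilyl)oxy]-3,4-dihydro-2H-chromene, via B-alkyl borane 22 (not isolated)
Conditions: 9-BBN (1.5 equiv), THF, 0 °C to rt; then Pd(dppf)Cl2·CH2Cl2 (cat.), AsPh3, K3PO4 (aq), DMF, 60 °C
Reagents that add atoms: none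
Why: 9-BBN adds anti-Markovnikov to the monosubstituted vinyl group only, placing boron on the carbon that becomes C4; after borate formation with aqueous base, oxidative addition of zerovalent palladium into the C4a–Br bond, intramolecular transmetalation and reductive elimination form the C4–C4a bond. The closest known reaction type is the intramolecular B-alkyl Suzuki–Miyaura coupling used to close five- and six-membered benzo-fused rings. The pyran ring closes as a six-membered ring through a seven-membered palladacycle that contains O1 and C2, and the gem-disubstitution at C2 favours cyclisation. No new stereocentre arises: C2, set in step 13, carries no hydrogen and is a spectator. The step needs site selectivity on the arene and chemoselectivity among three olefins: the bromine sits on the only position ortho to O1 that is not blocked (C8 bears the methyl), the two trisubstituted olefins are far slower towards 9-BBN than the vinyl group, and the dppf ligand should suppress β-hydride elimination of the alkylpalladium intermediate. The silyl ethers are expected to survive the borane and the basic coupling conditions.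

Step 15
Reactants: 23 (2S)-2,8-dimethyl-2-{(3E,7S,8R)-4,8,12-trimethyl-7,8-bis[(triethylsilyl)oxy]trideca-3,11-dien-1-yl}-6-[(triisopropylsilyl)oxy]-3,4-dihydro-2H-chromene
Product: 24 (2S)-2-[(3E,7S,8R)-7,8-dihydroxy-4,8,12-trimethyltrideca-3,11-dien-1-yl]-2,8-dimethyl-3,4-dihydro-2H-chromen-6-ol
Conditions: TBAF (4 equiv), AcOH (buffer), THF, 0 °C to rt, under argon
Reagents that add atoms: none
Why: Fluoride should cleave the two triethylsilyl ethers and the aryl triisopropylsilyl ether in one operation, with the acetic acid buffer keeping the electron-rich phenoxide from oxidising and no stereocentre being touched.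

**Compound list**

1 | 2-methylbenzene-1,4-diol (methylhydroquinone) | Cc1cc(O)ccc1O | starting material
2 | 2-methyl-4-[(triisopropylsilyl)oxy]phenol | Cc1cc(O[Si](C(C)C)(C(C)C)C(C)C)ccc1O | intermediate
3 | 2-bromo-6-methyl-4-[(triisopropylsilyl)oxy]phenol | Cc1cc(O[Si](C(C)C)(C(C)C)C(C)C)cc(Br)c1O | intermediate
4 | geraniol, (2E)-3,7-dimethylocta-2,6-dien-1-ol | CC(C)=CCC/C(C)=C/CO | starting material
5 | [(2R,3R)-3-methyl-3-(4-methylpent-3-en-1-yl)oxiran-2-yl]methanol | CC(C)=CCC[C@@]1(C)O[C@@H]1CO | intermediate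
6 | (2R,3R)-3,7-dimethyl-1-(phenylsulfanyl)oct-6-ene-2,3-diol | CC(C)=CCC[C@@](C)(O)[C@@H](O)CSc1ccccc1 | intermediate
7 | [(2R,3R)-2,3-dihydroxy-3,7-dimethyloct-6-en-1-yl](methyl)phenylsulfonium tetrafluoroborate | CC(C)=CCC[C@@](C)(O)[C@@H](O)C[S+](C)c1ccccc1.F[B-](F)(F)F | intermediate
8 | (2R)-6-methyl-2-[(2S)-oxiran-2-yl]hept-5-en-2-ol | CC(C)=CCC[C@@](C)(O)[C@@H]1CO1 | intermediate
9 | trimethyl(prop-1-yn-1-yl)silane | CC#C[Si](C)(C)C | starting material
10 | [3-(trimethylsilyl)prop-2-yn-1-yl]lithium | [Li]CC#C[Si](C)(C)C | intermediate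
11 | (5S,6R)-6,10-dimethyl-1-(trimethylsilyl)undec-9-en-1-yne-5,6-diol | CC(C)=CCC[C@@](C)(O)[C@@H](O)CCC#C[Si](C)(C)C | intermediate
12 | (5S,6R)-6,10-dimethylundec-9-en-1-yne-5,6-diol | CC(C)=CCC[C@@](C)(O)[C@@H](O)CCC#C | intermediate
13 | (5S,6R)-6,10-dimethyl-5,6-bis[(triethylsilyl)oxy]undec-9-en-1-yne | CC(C)=CCC[C@@](C)(O[Si](CC)(CC)CC)[C@@H](O[Si](CC)(CC)CC)CCC#C | intermediate
14 | dimethyl{(1E,5S,6R)-2,6,10-trimethyl-5,6-bis[(triethylsilyl)oxy]undeca-1,9-dien-1-yl}alumane | CC(C)=CCC[C@@](C)(O[Si](CC)(CC)CC)[C@@H](O[Si](CC)(CC)CC)CC/C(C)=C/[Al](C)C | intermediate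
15 | (1E,5S,6R)-1-iodo-2,6,10-trimethyl-5,6-bis[(triethylsilyl)oxy]undeca-1,9-diene | CC(C)=CCC[C@@](C)(O[Si](CC)(CC)CC)[C@@H](O[Si](CC)(CC)CC)CC/C(C)=C/I | intermediate
16 | (2E)-3-methylpent-2-en-4-yn-1-ol | OC/C=C(C)/C#C | starting material
17 | (2E)-3-methylpenta-2,4-dien-1-ol | OC/C=C(C)/C=C | intermediate
18 | 9-{[(2E)-5-(9-borabicyclo[3.3.1]nonan-9-yl)-3-methylpent-2-en-1-yl]oxy}-9-borabicyclo[3.3.1]nonane | C1CCC2CCCC1B2OC/C=C(C)/CCB1C2CCCC1CCC2 | intermediate
19 | (2E,6E,10S,11R)-3,7,11,15-tetramethyl-10,11-bis[(triethylsilyl)oxy]hexadeca-2,6,14-trien-1-ol | CC(C)=CCC[C@@](C)(O[Si](CC)(CC)CC)[C@@H](O[Si](CC)(CC)CC)CC/C(C)=C/CC/C(C)=C/CO | intermediate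
20 | methyl (2E,6E,10S,11R)-3,7,11,15-tetramethyl-10,11-bis[(triethylsilyl)oxy]hexadeca-2,6,14-trien-1-yl carbonate | CC(C)=CCC[C@@](C)(O[Si](CC)(CC)CC)[C@@H](O[Si](CC)(CC)CC)CC/C(C)=C/CC/C(C)=C/COC(=O)OC | intermediate
21 | 1-bromo-3-methyl-2-{[(3S,6E,10S,11R)-3,7,11,15-tetramethyl-10,11-bis[(triethylsilyl)oxy]hexadeca-1,6,14-trien-3-yl]oxy}-5-[(triisopropylsilyl)oxy]benzene | CC(C)=CCC[C@@](C)(O[Si](CC)(CC)CC)[C@@H](O[Si](CC)(CC)CC)CC/C(C)=C/CC[C@@](C)(C=C)Oc1c(C)cc(O[Si](C(C)C)(C(C)C)C(C)C)cc1Br | intermediate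
22 | 9-{(3R,6E,10S,11R)-3-{2-bromo-6-methyl-4-[(triisopropylsilyl)oxy]phenoxy}-3,7,11,15-tetramethyl-10,11-bis[(triethylsilyl)oxy]hexadeca-6,14-dien-1-yl}-9-borabicyclo[3.3.1]nonane (same spatial arrangement at the ether carbon as in 21) | CC(C)=CCC[C@@](C)(O[Si](CC)(CC)CC)[C@@H](O[Si](CC)(CC)CC)CC/C(C)=C/CC[C@@](C)(CCB1C2CCCC1CCC2)Oc1c(C)cc(O[Si](C(C)C)(C(C)C)C(C)C)cc1Br | intermediate
23 | (2S)-2,8-dimethyl-2-{(3E,7S,8R)-4,8,12-trimethyl-7,8-bis[(triethylsilyl)oxy]trideca-3,11-dien-1-yl}-6-[(triisopropylsilyl)oxy]-3,4-dihydro-2H-chromene | CC(C)=CCC[C@@](C)(O[Si](CC)(CC)CC)[C@@H](O[Si](CC)(CC)CC)CC/C(C)=C/CC[C@@]1(C)CCc2cc(O[Si](C(C)C)(C(C)C)C(C)C)cc(C)c2O1 | intermediate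
24 | (2S)-2-[(3E,7S,8R)-7,8-dihydroxy-4,8,12-trimethyltrideca-3,11-dien-1-yl]-2,8-dimethyl-3,4-dihydro-2H-chromen-6-ol | CC(C)=CCC[C@@](C)(O)[C@@H](O)CC/C(C)=C/CC[C@@]1(C)CCc2cc(O)cc(C)c2O1 | target

**Step count and risks**

Total step count: 15. Longest linear sequence: 12 steps (geraniol 4 to target 24, steps 3–9 and 11–15).

Steps most likely to fail:

Step 13. The doubly ortho-substituted phenoxide may attack the primary terminus of the π-allyl complex (linear ether), or enantioface selection may be poor. The fallback sets out from alcohol 19 and phenol 3 and comes back at 21, and it makes the configuration at C2 independent of the ligand. Sharpless asymmetric epoxidation of 19 with D-(−)-diethyl tartrate should give [(2R,3R)-3-methyl-3-{(3E,7S,8R)-4,8,12-trimethyl-7,8-bis[(triethylsilyl)oxy]trideca-3,11-dien-1-yl}oxiran-2-yl]methanol F1. Ti(OiPr)4-mediated opening of F1 by phenol 3 at the tertiary epoxide carbon, with inversion, should give the aryloxy diol F2. Deoxygenation of the vicinal diol to the olefin (PPh3, I2, imidazole, toluene, 80 °C; Garegg–Samuelsson conditions) then gives the vinyl group of 21.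

Step 14. Oxidative addition into the hindered, electron-rich C–Br bond may be slow, so that protodeboronation or β-hydride elimination of the alkylpalladium species overtakes ring closure. The fallback sets out from 21 and comes back at 23, closing the same bond by an anionic route. Borane 22 is oxidised (NaBO3·4H2O) to the primary alcohol F3, which is converted (TsCl, pyridine) into the tosylate F4. t-BuLi (2 equiv, THF, −78 °C) effects bromine–lithium exchange to the aryllithium F5, which closes the ring by intramolecular SN2 displacement of the tosylate (Parham cyclisation) to give 23.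

Step 6. The lithium alkoxide next to the epoxide may trigger Payne-type back-isomerisation to the 2,3-epoxide, or opening may stall. The fallback sets out from geraniol 4 and comes back at 11. Sharpless epoxidation with L-(+)-diethyl tartrate gives [(2S,3S)-3-methyl-3-(4-methylpent-3-en-1-yl)oxiran-2-yl]methanol F6. Its trifluoromethanesulfonate F7 (Tf2O, 2,6-lutidine, −78 °C) is displaced by lithium reagent 10 to give the epoxy alkyne F8. Acid-catalysed hydrolysis (HClO4 cat., THF/H2O) should open the trisubstituted epoxide at its tertiary carbon with inversion, giving 11.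

Further compounds

F1 | step 13 | [(2R,3R)-3-methyl-3-{(3E,7S,8R)-4,8,12-trimethyl-7,8-bis[(triethylsilyl)oxy]trideca-3,11-dien-1-yl}oxiran-2-yl]methanol | CC(C)=CCC[C@@](C)(O[Si](CC)(CC)CC)[C@@H](O[Si](CC)(CC)CC)CC/C(C)=C/CC[C@@]1(C)O[C@@H]1CO
F2 | step 13 | (2R,3S,6E,10S,11R)-3-{2-bromo-6-methyl-4-[(triisopropylsilyl)oxy]phenoxy}-3,7,11,15-tetramethyl-10,11-bis[(triethylsilyl)oxy]hexadeca-6,14-diene-1,2-diol | CC(C)=CCC[C@@](C)(O[Si](CC)(CC)CC)[C@@H](O[Si](CC)(CC)CC)CC/C(C)=C/CC[C@](C)(Oc1c(C)cc(O[Si](C(C)C)(C(C)C)C(C)C)cc1Br)[C@H](O)CO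
F3 | step 14 | (3S,6E,10S,11R)-3-{2-bromo-6-methyl-4-[(triisopropylsilyl)oxy]phenoxy}-3,7,11,15-tetramethyl-10,11-bis[(triethylsilyl)oxy]hexadeca-6,14-dien-1-ol | CC(C)=CCC[C@@](C)(O[Si](CC)(CC)CC)[C@@H](O[Si](CC)(CC)CC)CC/C(C)=C/CC[C@@](C)(CCO)Oc1c(C)cc(O[Si](C(C)C)(C(C)C)C(C)C)cc1Br
F4 | step 14 | (3S,6E,10S,11R)-3-{2-bromo-6-methyl-4-[(triisopropylsilyl)oxy]phenoxy}-3,7,11,15-tetramethyl-10,11-bis[(triethylsilyl)oxy]hexadeca-6,14-dien-1-yl 4-methylbenzenesulfonate | CC(C)=CCC[C@@](C)(O[Si](CC)(CC)CC)[C@@H](O[Si](CC)(CC)CC)CC/C(C)=C/CC[C@@](C)(CCOS(=O)(=O)c1ccc(C)cc1)Oc1c(C)cc(O[Si](C(C)C)(C(C)C)C(C)C)cc1Br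
F5 | step 14 | aryllithium formed from F4 by bromine–lithium exchange (lithium in place of bromine) | CC(C)=CCC[C@@](C)(O[Si](CC)(CC)CC)[C@@H](O[Si](CC)(CC)CC)CC/C(C)=C/CC[C@@](C)(CCOS(=O)(=O)c1ccc(C)cc1)Oc1c(C)cc(O[Si](C(C)C)(C(C)C)C(C)C)cc1[Li]
F6 | step 6 | [(2S,3S)-3-methyl-3-(4-methylpent-3-en-1-yl)oxiran-2-yl]methanol | CC(C)=CCC[C@]1(C)O[C@H]1CO
F7 | step 6 | [(2S,3S)-3-methyl-3-(4-methylpent-3-en-1-yl)oxiran-2-yl]methyl trifluoromethanesulfonate | CC(C)=CCC[C@]1(C)O[C@H]1COS(=O)(=O)C(F)(F)F
F8 | step 6 | trimethyl{5-[(2S,3S)-3-methyl-3-(4-methylpent-3-en-1-yl)oxiran-2-yl]pent-1-yn-1-yl}silane | CC(C)=CCC[C@]1(C)O[C@H]1CCC#C[Si](C)(C)C
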